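Which flask holds more target after 20 min, west at 110 °C or north-west at 130 °C, each with 1.10 equiv of partner?

all flasks: starting material 0.30 M

|  | partner | temperature | remark | time |
|---|---|---|---|---|
| epsilon | 1.5 equiv | 115 °C | run made earlier |  |
| theta | 2.4 equiv | 126 °C | run made earlier |  |
| west | 1.10 equiv | 110 °C |  | 20 min |
| north-west | 1.10 equiv | 130 °C |  | 20 min |

| run | time / min | target / % |
|---|---|---|
| epsilon | 2.50 | 27.2 |
| epsilon | 5.00 | 36.7 |
| epsilon | 8.00 | 40.2 |
| epsilon | 10.0 | 41.4 |
| epsilon | 12.0 | 42.0 |
| epsilon | 15.0 | 42.4 |
| theta | 0.667 | 26.6 |
| theta | 0.833 | 30.8 |
| theta | 2.00 | 43.4 |
| theta | 2.50 | 45.4 |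
| theta | 5.00 | 47.4 |
| theta | 6.00 | 47.6 |

(readings scatter by 0.3 percentage points)

- percent here means starting material units held: one self-condensation product counts as two
- what was read earlier has a scatter of 0.3 percentage points, one standard deviation
- what may be going on: 2 starting material -> self-condensation product; starting material + partner <-> adduct; adduct -> target; adduct -> decomposed reagent

* the best flask by amount of target, in percent of the starting material charged; "all alike" if 1.5 percentage points covers them all (west / north-west / all alike)
* amount of target at the end, in percent of the starting material charged, west
* amount of target at the end, in percent of the starting material charged, north-west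

We reckon with the plateau rise, the difference between the last readings of the theta and epsilon runs:

D = 47.6 % − 42.4 % = 5.2 percentage points

We test in turn what could upset a reckoning built on it. A last theta reading off by 0.3 points moves the north-west estimate by only 0.41 points. Time looks minor too: in the epsilon run the gap to the last reading halves every 1.77 min, far shorter than 20 min, though west is the flask to doubt.

What matters is how D divides. The theta run differs from the epsilon run in both temperature and partner. If D belongs to partner, both flasks sit near 40.1 %. If it belongs to temperature:

west = 42.4 % + D × (110 °C − 115 °C) / (126 °C − 115 °C) = 40.0 %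

north-west = 47.6 % + D × (130 °C − 126 °C) / (126 °C − 115 °C) = 49.5 %

West comes out alike either way, so north-west is the flask to watch. We choose temperature, since the last theta reading still leaves 52.4 % of the starting material not found as target at 2.4 equiv of partner.

The forecast also names north-west, but it sees “little clear temperature effect” and gives west 33.5 % (28 % to 38 %) and north-west 37 % (32 % to 42 %).

The simulation gives north-west: west 38.0 %, north-west 47.2 %.

    2 starting material → self-condensation product (k = 0.0760 /M/min, Ea = 100 kJ/mol)
    starting material + partner ⇌ adduct (K = 6.30 /M, k = 10.0 /M/min, Ea = 64.0 kJ/mol, ΔH = 4.00 kJ/mol)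
    adduct → target (k = 0.200 /min, Ea = 118 kJ/mol)
    adduct → decomposed reagent (k = 0.280 /min, Ea = 98.0 kJ/mol)
    (constants at 110 °C)

West stands 2.0 points below our line and north-west 2.3 points below it, so the flasks lie 9.2 points apart against the line's 9.5 points. Take the north-west recipe at 105 °C: the same line gives 37.7 %. That neighbouring flask holds 33.9 % of target at 20.0 min, with 7.90 % of starting material and 2.75 % of adduct still present.

(Readings and results come from a simulation with constants of no real substance; the scatter is artificial.)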